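The route rests on disconnecting the bond between the carbinol carbon (C5) and the adjacent ring-fusion carbon (C6) of the seven-membered carbocycle. These two atoms and the cyclopentene C8=C9 bond form a homoallylic alcohol that spans the ring fusion, the retron of a carbonyl allylation. An intramolecular Nozaki–Hiyama–Kishi reaction joins two electrophilic carbons after polarity reversal by CrCl2: it closes the seven-membered ring last, sets C5 and C6, and shifts the ring alkene into place. The precursor is a 2-methylcyclopentenyl chloride whose neighbouring stereocentre carries a 1,1-disubstituted alkene tether ending in an α-branched aldehyde with the finished acetoxy-oxolane side chain.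

Key step: step 17

Remarks on the chemistry (made before the steps):
- Atom labels: C1 = carbon bearing the exocyclic methylene; C2, C3 = the two ring methylenes; C4 = ring CH bearing the oxolane; C5 = carbinol carbon; C6 (next to C5) and C7 = ring-fusion carbons; C8 = methyl-bearing alkene carbon; C9 = alkene CH; C10 = cyclopentene CH2.
- Assumption: allylic chloride 24 is expected as a mixture of allylic regio- and stereoisomers. It is drawn as the product of direct substitution with inversion, and the mixture is used as such because all isomers give the same allylchromium species.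
- Some CIP descriptors change along the route through priority changes only (ring carbon C7: R in 13–18, S in 20–24, R in 26; C4: R in the alcohols and acetates, S in the aldehydes). No centre is inverted.
- Nerol, (4R)-4-benzyl-1,3-oxazolidin-2-one, pent-4-enoyl chloride and methacrolein are commercial. The L-fructose-derived Shi ketone is the enantiomer of the common catalyst and is available from L-sorbose.

**Side-chain fragment (steps 1–4)**

Step 1
Reactants: 1 nerol
Product: 2 [(2S,3R)-3-methyl-3-(4-methylpent-3-en-1-yl)oxiran-2-yl]methanol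
Conditions: Ti(OiPr)4 (cat.), L-(+)-diethyl tartrate (cat.), t-BuOOH, 4 Å MS, CH2Cl2, −20 °C
Reagents that add atoms: tert-butyl hydroperoxide, CC(C)(C)OO
Why: Sharpless asymmetric epoxidation, in which the titanium tartrate complex delivers oxygen to one face of the allylic alcohol alkene only, so that both epoxide carbons (later C4 and the quaternary oxolane carbon) are set by the catalyst while the remote trisubstituted alkene stays untouched.

Step 2
Reactants: 2 [(2S,3R)-3-methyl-3-(4-methylpent-3-en-1-yl)oxiran-2-yl]methanol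
Product: 3 (2R,3R)-2-ethenyl-3,7-dimethyloct-6-ene-1,3-diol
Conditions: CH2=CHMgBr (4 equiv), CuI (15 mol %), THF/Et2O, −40 to −10 °C; aq. NH4Cl
Reagents that add atoms: vinylmagnesium bromide, C=C[Mg]Br
Why: copper-catalysed Grignard opening of a 2,3-epoxy alcohol, in which the vinyl cuprate attacks the less substituted epoxide carbon in an SN2 sense with inversion, which sets C4 and leaves the tertiary C–O bond with its configuration.

Step 3
Reactants: 3 (2R,3R)-2-ethenyl-3,7-dimethyloct-6-ene-1,3-diol
Product: 5 (2R)-2-[(2R,5R)-5-(2-hydroxypropan-2-yl)-2-methyloxolan-2-yl]but-3-en-1-ol, via epoxy diol 4 (not isolated)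
Conditions: 1,2:4,5-di-O-isopropylidene-β-L-erythro-2,3-hexodiulo-2,6-pyranose (L-fructose-derived Shi ketone, 30 mol %), Oxone (2KHSO5·KHSO4·K2SO4), K2CO3, Bu4NHSO4, MeCN/CH2(OMe)2/aq. Na2B4O7 buffer, 0 °C; then camphor-10-sulfonic acid (10 mol %), CH2Cl2, 0 °C
Reagents that add atoms: potassium peroxymonosulfate (active part of Oxone), [K+].[O-]S(=O)(=O)OO
Why: Shi asymmetric epoxidation, in which the chiral dioxirane should epoxidise the electron-rich trisubstituted alkene (not the vinyl group) with catalyst-controlled facial selectivity to the (S)-epoxide, followed by acid-catalysed 5-exo-tet epoxide opening by the tertiary hydroxyl with inversion at the secondary epoxide carbon, which sets the second oxolane stereocentre and places the 2-hydroxypropan-2-yl group trans to the C4 substituent.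

Step 4
Reactants: 5 (2R)-2-[(2R,5R)-5-(2-hydroxypropan-2-yl)-2-methyloxolan-2-yl]but-3-en-1-ol
Product: 6 (2R)-2-[(2R,5R)-5-[2-(acetyloxy)propan-2-yl]-2-methyloxolan-2-yl]but-3-en-1-yl acetate
Conditions: Ac2O (excess), Et3N, 4-(dimethylamino)pyridine, CH2Cl2, 40 °C
Reagents that add atoms: acetic anhydride, CC(=O)OC(C)=O
Why: nucleophile-catalysed (acylpyridinium) acetylation, which should esterify the primary and, more slowly, the hindered tertiary hydroxyl; this installs the tertiary acetate of the target and a temporary primary acetate without touching any stereocentre.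

**Ring fragment (steps 5–11)**

Step 5
Reactants: 7 (4R)-4-benzyl-1,3-oxazolidin-2-one; 8 pent-4-enoyl chloride
Product: 9 (4R)-4-benzyl-3-(pent-4-enoyl)-1,3-oxazolidin-2-one
Conditions: Et3N, 4-(dimethylamino)pyridine (10 mol %), CH2Cl2, 0 °C to rt
Reagents that add atoms: none
Why: N-acylation of the oxazolidinone through an acylpyridinium intermediate, a standard way to attach the Evans auxiliary; no stereocentre is formed.

Step 6
Reactants: 9 (4R)-4-benzyl-3-(pent-4-enoyl)-1,3-oxazolidin-2-one; 10 methacrolein
Product: 12 (4R)-4-benzyl-3-[(2R,3R)-3-hydroxy-4-methyl-2-(prop-2-en-1-yl)pent-4-enoyl]-1,3-oxazolidin-2-one, via Z-boron enolate 11 (not isolated)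
Conditions: Bu2BOTf, Et3N, CH2Cl2, 0 °C; then 10, −78 to 0 °C; H2O2, pH 7 buffer, MeOH
Reagents that add atoms: none
Why: Evans syn aldol reaction, in which the Z-dibutylboron enolate reacts through a Zimmerman–Traxler chair with the auxiliary shielding one enolate face, which sets the α-carbon (the later ring-fusion carbon C7) and the syn carbinol centre (later erased).

Step 7
Reactants: 12 (4R)-4-benzyl-3-[(2R,3R)-3-hydroxy-4-methyl-2-(prop-2-en-1-yl)pent-4-enoyl]-1,3-oxazolidin-2-one
Product: 13 (4R)-4-benzyl-3-{[(1R,2R)-2-hydroxy-3-methylcyclopent-3-en-1-yl]carbonyl}-1,3-oxazolidin-2-one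
Conditions: (H2IMes)(PCy3)Cl2Ru=CHPh (second-generation Grubbs catalyst, 3 mol %), CH2Cl2 (0.02 M), 40 °C
Reagents that add atoms: none
Why: ring-closing olefin metathesis of the terminal alkene with the 1,1-disubstituted alkene, driven by loss of ethene, which should give the methyl-substituted cyclopentene without touching the two stereocentres.

Step 8
Reactants: 13 (4R)-4-benzyl-3-{[(1R,2R)-2-hydroxy-3-methylcyclopent-3-en-1-yl]carbonyl}-1,3-oxazolidin-2-one
Product: 14 (1R,2R)-2-hydroxy-N-methoxy-N,3-dimethylcyclopent-3-ene-1-carboxamide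
Conditions: MeNH(OMe)·HCl, AlMe3, CH2Cl2, −10 °C to rt
Reagents that add atoms: N,O-dimethylhydroxylamine hydrochloride, CNOC.Cl
Why: Weinreb aminolysis by an aluminium amide, which is anchored by the free β-hydroxyl, attacks the exocyclic imide carbonyl and releases the auxiliary under non-enolising conditions, so the α-stereocentre is kept.

Step 9
Reactants: 14 (1R,2R)-2-hydroxy-N-methoxy-N,3-dimethylcyclopent-3-ene-1-carboxamide
Product: 15 (1R,2R)-2-[(tert-butyldimethylsilyl)oxy]-N-methoxy-N,3-dimethylcyclopent-3-ene-1-carboxamide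
Conditions: TBSOTf, 2,6-lutidine, CH2Cl2, −78 to 0 °C
Reagents that add atoms: tert-butyldimethylsilyl trifluoromethanesulfonate, CC(C)(C)[Si](C)(C)OS(=O)(=O)C(F)(F)F
Why: silylation of the hindered secondary allylic alcohol with the reactive silyl triflate, which protects the oxygen that later becomes the leaving group of the allyl donor.

Step 10
Reactants: 15 (1R,2R)-2-[(tert-butyldimethylsilyl)oxy]-N-methoxy-N,3-dimethylcyclopent-3-ene-1-carboxamide
Product: 16 1-[(1R,2R)-2-[(tert-butyldimethylsilyl)oxy]-3-methylcyclopent-3-en-1-yl]ethan-1-one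
Conditions: MeMgBr, THF, 0 °C; aq. NH4Cl
Reagents that add atoms: methylmagnesium bromide, C[Mg]Br
Why: Weinreb ketone synthesis, in which the chelated tetrahedral magnesium intermediate prevents over-addition and collapses to the methyl ketone only on work-up, without epimerising the α-centre.

Step 11
Reactants: 16 1-[(1R,2R)-2-[(tert-butyldimethylsilyl)oxy]-3-methylcyclopent-3-en-1-yl]ethan-1-one
Product: 18 1-[(1R,2R)-2-[(tert-butyldimethylsilyl)oxy]-3-methylcyclopent-3-en-1-yl]ethenyl trifluoromethanesulfonate, via potassium enolate 17 (not isolated)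
Conditions: KN(SiMe3)2, THF, −78 °C; then PhNTf2, −78 to −20 °C
Reagents that add atoms: N-phenylbis(trifluoromethanesulfonimide), O=S(=O)(N(c1ccccc1)S(=O)(=O)C(F)(F)F)C(F)(F)F
Why: kinetic enolisation with a bulky amide base at the unhindered methyl group (not at the substituted α-methine, so the stereocentre is kept) and O-sulfonylation of the enolate, which gives the 1,1-disubstituted enol triflate that carries the future exocyclic methylene.

**Union and endgame (steps 12–17)**

Step 12
Reactants: 6 (2R)-2-[(2R,5R)-5-[2-(acetyloxy)propan-2-yl]-2-methyloxolan-2-yl]but-3-en-1-yl acetate; 18 1-[(1R,2R)-2-[(tert-butyldimethylsilyl)oxy]-3-methylcyclopent-3-en-1-yl]ethenyl trifluoromethanesulfonate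
Product: 20 (2R)-2-[(2R,5R)-5-[2-(acetyloxy)propan-2-yl]-2-methyloxolan-2-yl]-5-[(1S,2R)-2-[(tert-butyldimethylsilyl)oxy]-3-methylcyclopent-3-en-1-yl]hex-5-en-1-yl acetate, via B-alkyl-9-BBN borane 19 (not isolated)
Conditions: 6, 9-BBN, THF, rt to 45 °C; then 18, Pd(dppf)Cl2 (5 mol %), AsPh3, Cs2CO3, DMF/H2O, rt
Reagents that add atoms: none
Why: anti-Markovnikov hydroboration of the vinyl group followed by B-alkyl Suzuki–Miyaura coupling with the enol triflate, which joins C2 to C1 and delivers the 1,1-disubstituted alkene under conditions that the acetates and the silyl ether should tolerate; no stereocentre is involved.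

Step 13
Reactants: 20 (2R)-2-[(2R,5R)-5-[2-(acetyloxy)propan-2-yl]-2-methyloxolan-2-yl]-5-[(1S,2R)-2-[(tert-butyldimethylsilyl)oxy]-3-methylcyclopent-3-en-1-yl]hex-5-en-1-yl acetate
Product: 21 2-[(2R,5R)-5-[(2R)-5-[(1S,2R)-2-[(tert-butyldimethylsilyl)oxy]-3-methylcyclopent-3-en-1-yl]-1-hydroxyhex-5-en-2-yl]-5-methyloxolan-2-yl]propan-2-yl acetate
Conditions: K2CO3 (0.3 equiv), MeOH, 0 °C
Reagents that add atoms: none
Why: base-catalysed transesterification (methanolysis), which should cleave the unhindered primary acetate much faster than the tertiary acetate flanked by two methyl groups and the oxolane ring.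

Step 14
Reactants: 21 2-[(2R,5R)-5-[(2R)-5-[(1S,2R)-2-[(tert-butyldimethylsilyl)oxy]-3-methylcyclopent-3-en-1-yl]-1-hydroxyhex-5-en-2-yl]-5-methyloxolan-2-yl]propan-2-yl acetate
Product: 22 2-[(2R,5R)-5-[(2S)-5-[(1S,2R)-2-[(tert-butyldimethylsilyl)oxy]-3-methylcyclopent-3-en-1-yl]-1-oxohex-5-en-2-yl]-5-methyloxolan-2-yl]propan-2-yl acetate
Conditions: Dess–Martin periodinane, NaHCO3, CH2Cl2, 0 °C to rt
Reagents that add atoms: none
Why: Dess–Martin oxidation of the primary alcohol under buffered, non-basic conditions, which should give the α-branched aldehyde without epimerising C4, a centre shielded by the adjacent quaternary carbon.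

Step 15
Reactants: 22 2-[(2R,5R)-5-[(2S)-5-[(1S,2R)-2-[(tert-butyldimethylsilyl)oxy]-3-methylcyclopent-3-en-1-yl]-1-oxohex-5-en-2-yl]-5-methyloxolan-2-yl]propan-2-yl acetate
Product: 23 2-[(2R,5R)-5-[(2S)-5-[(1S,2R)-2-hydroxy-3-methylcyclopent-3-en-1-yl]-1-oxohex-5-en-2-yl]-5-methyloxolan-2-yl]propan-2-yl acetate
Conditions: HF·pyridine, pyridine, THF, 0 °C to rt
Reagents that add atoms: none
Why: fluoride-driven desilylation (Si–F bond formation) under buffered, weakly acidic conditions, which frees the allylic alcohol while the aldehyde α-centre, the tertiary acetate and the oxolane are left alone.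

Step 16
Reactants: 23 2-[(2R,5R)-5-[(2S)-5-[(1S,2R)-2-hydroxy-3-methylcyclopent-3-en-1-yl]-1-oxohex-5-en-2-yl]-5-methyloxolan-2-yl]propan-2-yl acetate
Product: 24 2-[(2R,5R)-5-[(2S)-5-[(1S,2S)-2-chloro-3-methylcyclopent-3-en-1-yl]-1-oxohex-5-en-2-yl]-5-methyloxolan-2-yl]propan-2-yl acetate
Conditions: N-chlorosuccinimide, Me2S (premixed), CH2Cl2, −20 to 0 °C; used crude
Reagents that add atoms: N-chlorosuccinimide, O=C1CCC(=O)N1Cl
Why: Corey–Kim chlorination, in which the alkoxysulfonium salt of the allylic alcohol is displaced by chloride under neutral conditions that an aldehyde tolerates; the configuration and position of the C–Cl bond do not matter because the next step passes through a delocalised allyl species.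

Step 17
Reactants: 24 2-[(2R,5R)-5-[(2S)-5-[(1S,2S)-2-chloro-3-methylcyclopent-3-en-1-yl]-1-oxohex-5-en-2-yl]-5-methyloxolan-2-yl]propan-2-yl acetate
Product: 26 target, via allylchromium dichloride 25 (not isolated)
Conditions: CrCl2 (8 equiv), LiI (cat.), THF, rt, slow addition of 24 (final 0.005 M); aq. NH4Cl
Reagents that add atoms: none
Why: Two equivalents of CrCl2 (divalent chromium) reduce the allylic C–Cl bond through an allyl radical to the allylchromium dichloride 25 (trivalent chromium), whose allyl termini equilibrate and which adds to the aldehyde through its γ-carbon C6 with allyl transposition, so that the alkene ends at C8=C9; the closest known reaction type is the intramolecular Nozaki–Hiyama–Kishi allylation used for medium and large carbocycles. The seven-membered ring is closed by C5–C6 bond formation as a 7-exo-trig attack on the aldehyde carbonyl, the cyclopentene and oxolane rings being already in place. C6 is controlled by the tether on the neighbouring stereocentre C7, which can deliver the aldehyde only to the allyl face it occupies and so gives the cis ring fusion. C5 is controlled by the six-membered chromium-bridged transition state (chromium bound to C9 and to the carbonyl oxygen on the same ring face), in which the oxygen lies over the cyclopentene and C4 points outward, so that H5 should end syn to H6 as in the target. The step needs γ- over α-attack, secured because only C6 is within reach of the tethered aldehyde, aldehyde over ester chemoselectivity, inherent to allylchromium reagents, and cyclisation over intermolecular coupling, secured by high dilution.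

**Compound list**

1 | nerol, (2Z)-3,7-dimethylocta-2,6-dien-1-ol | CC(C)=CCC/C(C)=C\CO | starting material
2 | [(2S,3R)-3-methyl-3-(4-methylpent-3-en-1-yl)oxiran-2-yl]methanol | OC[C@@H]1O[C@]1(C)CCC=C(C)C | intermediate
3 | (2R,3R)-2-ethenyl-3,7-dimethyloct-6-ene-1,3-diol | C=C[C@@H]([C@](C)(O)CCC=C(C)C)CO | intermediate
4 | (2R,3R)-5-[(2S)-3,3-dimethyloxiran-2-yl]-2-ethenyl-3-methylpentane-1,3-diol (epoxy diol) | C=C[C@@H]([C@](C)(O)CC[C@@H]1OC1(C)C)CO | intermediate (not isolated)
5 | (2R)-2-[(2R,5R)-5-(2-hydroxypropan-2-yl)-2-methyloxolan-2-yl]but-3-en-1-ol | C=C[C@@H]([C@@]1(C)CC[C@H](C(C)(C)O)O1)CO | intermediate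
6 | (2R)-2-[(2R,5R)-5-[2-(acetyloxy)propan-2-yl]-2-methyloxolan-2-yl]but-3-en-1-yl acetate | C=C[C@@H]([C@@]1(C)CC[C@H](C(C)(C)OC(C)=O)O1)COC(C)=O | intermediate
7 | (4R)-4-benzyl-1,3-oxazolidin-2-one | O=C1N[C@H](Cc2ccccc2)CO1 | starting material
8 | pent-4-enoyl chloride | C=CCCC(Cl)=O | starting material
9 | (4R)-4-benzyl-3-(pent-4-enoyl)-1,3-oxazolidin-2-one | C=CCCC(=O)N1[C@H](Cc2ccccc2)COC1=O | intermediate
10 | methacrolein, 2-methylprop-2-enal | C=C(C)C=O | starting material
11 | (4R)-4-benzyl-3-[(1Z)-1-(dibutylboranyloxy)penta-1,4-dien-1-yl]-1,3-oxazolidin-2-one (Z-boron enolate of 9) | C=CC/C=C(\OB(CCCC)CCCC)N1[C@H](Cc2ccccc2)COC1=O | intermediate (not isolated)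
12 | (4R)-4-benzyl-3-[(2R,3R)-3-hydroxy-4-methyl-2-(prop-2-en-1-yl)pent-4-enoyl]-1,3-oxazolidin-2-one | O=C(N1[C@H](Cc2ccccc2)COC1=O)[C@H](CC=C)[C@@H](O)C(C)=C | intermediate
13 | (4R)-4-benzyl-3-{[(1R,2R)-2-hydroxy-3-methylcyclopent-3-en-1-yl]carbonyl}-1,3-oxazolidin-2-one (cis) | O=C(N1[C@H](Cc2ccccc2)COC1=O)[C@@H]1CC=C(C)[C@@H]1O | intermediate
14 | (1R,2R)-2-hydroxy-N-methoxy-N,3-dimethylcyclopent-3-ene-1-carboxamide | CON(C)C(=O)[C@@H]1CC=C(C)[C@@H]1O | intermediate
15 | (1R,2R)-2-[(tert-butyldimethylsilyl)oxy]-N-methoxy-N,3-dimethylcyclopent-3-ene-1-carboxamide | CON(C)C(=O)[C@@H]1CC=C(C)[C@@H]1O[Si](C)(C)C(C)(C)C | intermediate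
16 | 1-[(1R,2R)-2-[(tert-butyldimethylsilyl)oxy]-3-methylcyclopent-3-en-1-yl]ethan-1-one | CC(=O)[C@@H]1CC=C(C)[C@@H]1O[Si](C)(C)C(C)(C)C | intermediate
17 | potassium 1-[(1R,2R)-2-[(tert-butyldimethylsilyl)oxy]-3-methylcyclopent-3-en-1-yl]ethen-1-olate (kinetic enolate of 16) | [K+].C=C([O-])[C@@H]1CC=C(C)[C@@H]1O[Si](C)(C)C(C)(C)C | intermediate (not isolated)
18 | 1-[(1R,2R)-2-[(tert-butyldimethylsilyl)oxy]-3-methylcyclopent-3-en-1-yl]ethenyl trifluoromethanesulfonate | C=C(OS(=O)(=O)C(F)(F)F)[C@@H]1CC=C(C)[C@@H]1O[Si](C)(C)C(C)(C)C | intermediate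
19 | (2R)-2-[(2R,5R)-5-[2-(acetyloxy)propan-2-yl]-2-methyloxolan-2-yl]-4-(9-borabicyclo[3.3.1]nonan-9-yl)butyl acetate | CC(=O)OC[C@@H](CCB1C2CCCC1CCC2)[C@@]1(C)CC[C@H](C(C)(C)OC(C)=O)O1 | intermediate (not isolated)
20 | (2R)-2-[(2R,5R)-5-[2-(acetyloxy)propan-2-yl]-2-methyloxolan-2-yl]-5-[(1S,2R)-2-[(tert-butyldimethylsilyl)oxy]-3-methylcyclopent-3-en-1-yl]hex-5-en-1-yl acetate | CC(=O)OC[C@@H](CCC(=C)[C@@H]1CC=C(C)[C@@H]1O[Si](C)(C)C(C)(C)C)[C@@]1(C)CC[C@H](C(C)(C)OC(C)=O)O1 | intermediate
21 | 2-[(2R,5R)-5-[(2R)-5-[(1S,2R)-2-[(tert-butyldimethylsilyl)oxy]-3-methylcyclopent-3-en-1-yl]-1-hydroxyhex-5-en-2-yl]-5-methyloxolan-2-yl]propan-2-yl acetate | OC[C@@H](CCC(=C)[C@@H]1CC=C(C)[C@@H]1O[Si](C)(C)C(C)(C)C)[C@@]1(C)CC[C@H](C(C)(C)OC(C)=O)O1 | intermediate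
22 | 2-[(2R,5R)-5-[(2S)-5-[(1S,2R)-2-[(tert-butyldimethylsilyl)oxy]-3-methylcyclopent-3-en-1-yl]-1-oxohex-5-en-2-yl]-5-methyloxolan-2-yl]propan-2-yl acetate | O=C[C@@H](CCC(=C)[C@@H]1CC=C(C)[C@@H]1O[Si](C)(C)C(C)(C)C)[C@@]1(C)CC[C@H](C(C)(C)OC(C)=O)O1 | intermediate
23 | 2-[(2R,5R)-5-[(2S)-5-[(1S,2R)-2-hydroxy-3-methylcyclopent-3-en-1-yl]-1-oxohex-5-en-2-yl]-5-methyloxolan-2-yl]propan-2-yl acetate | O=C[C@@H](CCC(=C)[C@@H]1CC=C(C)[C@@H]1O)[C@@]1(C)CC[C@H](C(C)(C)OC(C)=O)O1 | intermediate
24 | 2-[(2R,5R)-5-[(2S)-5-[(1S,2S)-2-chloro-3-methylcyclopent-3-en-1-yl]-1-oxohex-5-en-2-yl]-5-methyloxolan-2-yl]propan-2-yl acetate (one allylic isomer drawn) | O=C[C@@H](CCC(=C)[C@@H]1CC=C(C)[C@H]1Cl)[C@@]1(C)CC[C@H](C(C)(C)OC(C)=O)O1 | intermediate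
25 | dichloro{(1S,4R)-4-[(5S)-5-[(2R,5R)-5-[2-(acetyloxy)propan-2-yl]-2-methyloxolan-2-yl]-6-oxohex-1-en-2-yl]-2-methylcyclopent-2-en-1-yl}chromium (reactive σ-allyl isomer, chromium cis to the tether, solvent ligands omitted) | O=C[C@@H](CCC(=C)[C@@H]1C[C@H]([Cr](Cl)Cl)C(C)=C1)[C@@]1(C)CC[C@H](C(C)(C)OC(C)=O)O1 | intermediate (not isolated)
26 | 2-[(2R,5R)-5-[(3aR,4S,5R,8aR)-4-hydroxy-3-methyl-8-methylidene-1,3a,4,5,6,7,8,8a-octahydroazulen-5-yl]-5-methyloxolan-2-yl]propan-2-yl acetate | C=C1CC[C@@H]([C@@]2(C)CC[C@H](C(C)(C)OC(C)=O)O2)[C@@H](O)[C@H]2C(C)=CC[C@@H]12 | target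

**Totals**

Total step count: 17.
Longest linear sequence: 13 steps (steps 5–17, from 7).

**Steps most likely to fail, with fallbacks**

Step 17. The seven-membered ring closure may be outrun by protonation or dimerisation of the allylchromium species, or by a Lewis-acid-promoted type 2 carbonyl-ene closure of the aldehyde onto the 1,1-disubstituted alkene. Facial selectivity at the carbinol carbon may also erode if the bridged transition state is not followed. The fallback replaces the stoichiometric chromium reagent by a catalytic π-allylpalladium umpolung and sets out from hydroxy aldehyde 23. Acetylation of the cyclopentenol (Ac2O, pyridine, 4-(dimethylamino)pyridine, 0 °C) should give the allylic acetate F1. Pd(PPh3)4 (zerovalent palladium, 5 mol %) would ionise F1 to a π-allylpalladium complex, which InI (monovalent indium, 2 equiv, THF, rt, high dilution) reduces to an allylindium species. This species should add to the tethered aldehyde through the same cyclic six-membered array, so the fallback comes back to the route at 26.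

Step 3. The acid-mediated epoxide opening may go partly 6-endo at the tertiary epoxide carbon to an oxane, and facial control in the epoxidation by the less common catalyst enantiomer may be incomplete. The fallback drops the epoxide altogether: it sets out from diol 3 and comes back at 5 in one operation, so it makes no new compound (F0). A cobalt-catalysed aerobic oxidative cyclisation of the Mukaiyama type is used: Co(modp)2 (modp = 1-morpholinocarbamoyl-4,4-dimethylpentane-1,3-dionate; divalent cobalt), O2, t-BuOOH (cat.), i-PrOH, 55 °C. This closure is 5-exo only and should place the new 2-hydroxypropan-2-yl group trans to the larger substituent of the tertiary carbinol, as the target requires.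

Step 12. Hydroboration of the hindered vinyl group or transmetalation of the branched alkylborane may be slow, so that hydrolysis or reduction of the enol triflate takes over. The fallback changes the organometallic partner and isolates it. It sets out from diacetate 6: hydroboration as before (borane 19) and oxidation with NaBO3·4H2O should give the primary alcohol F2, and I2/PPh3/imidazole the iodide F3. Zinc dust with LiCl in THF should then give the alkylzinc iodide F4, which tolerates both acetates. Negishi coupling of F4 with triflate 18 (Pd(PPh3)4, THF/DMA, rt to 40 °C) comes back to the route at 20.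

Further compounds
F1 | step 17 | (1R,5S)-5-[(5S)-5-[(2R,5R)-5-[2-(acetyloxy)propan-2-yl]-2-methyloxolan-2-yl]-6-oxohex-1-en-2-yl]-2-methylcyclopent-2-en-1-yl acetate | O=C[C@@H](CCC(=C)[C@@H]1CC=C(C)[C@@H]1OC(C)=O)[C@@]1(C)CC[C@H](C(C)(C)OC(C)=O)O1
F0 | step 3 | none | none
F2 | step 12 | (2R)-2-[(2R,5R)-5-[2-(acetyloxy)propan-2-yl]-2-methyloxolan-2-yl]-4-hydroxybutyl acetate | CC(=O)OC[C@@H](CCO)[C@@]1(C)CC[C@H](C(C)(C)OC(C)=O)O1
F3 | step 12 | (2R)-2-[(2R,5R)-5-[2-(acetyloxy)propan-2-yl]-2-methyloxolan-2-yl]-4-iodobutyl acetate | CC(=O)OC[C@@H](CCI)[C@@]1(C)CC[C@H](C(C)(C)OC(C)=O)O1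
F4 | step 12 | {(3R)-4-(acetyloxy)-3-[(2R,5R)-5-[2-(acetyloxy)propan-2-yl]-2-methyloxolan-2-yl]butyl}(iodo)zinc | CC(=O)OC[C@@H](CC[Zn]I)[C@@]1(C)CC[C@H](C(C)(C)OC(C)=O)O1
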